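**Plan**

1. Retrosynthesis: the two aryl O–CH3 bonds are cut first, then the CH2–CH2 bond between ring D and C-1 of the dibenzofuran (ring A), which opens the 18-membered ring to a chain with two CH2Br ends. Next come the C-7–CH2 bond of the other ethano bridge, the furan C–O and biaryl C–C bonds of rings A/B, and the diaryl ether C–O bond of rings C/D.
2. Forward: a Suzuki biaryl (rings A and B) closes to the dibenzofuran by intramolecular displacement of fluoride. A ring C/ring D diaryl ether carrying a vinyl group is then attached at C-7 by hydroboration and B-alkyl Suzuki coupling.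
3. Both ester carbons become CH2Br, and the macrocycle closes last by an intramolecular Wurtz coupling that makes the ring D–CH2–CH2–ring A bond directly at the oxidation level of the target. Demethylation ends the route.
4. Enabling feature: both carbons of that bond are primary benzylic carbons, one para to the ether oxygen on ring D and one on C-1 of ring A. Each can therefore travel as a methyl ester and then a bromide, and either can become the benzylic carbanion. The meta-linked ring C, the bent diaryl ether and the ethano bridge at C-7 bring the two ends within reach.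
5. Stereochemistry: the target has no stereocentre and no alkene geometry, and the macrocycle is assumed to be conformationally mobile, so nothing has to be controlled.

Key step: step 9

**Route**

Step 1
Reactants: 1 methyl 2-bromo-3,5-dimethoxybenzoate; 2 (4-chloro-2-fluorophenyl)boronic acid
Product: 3 methyl 2-(4-chloro-2-fluorophenyl)-3,5-dimethoxybenzoate
Conditions: Pd(PPh3)4 (5 mol%), K2CO3, DME/H2O, 90 °C
Reagents that add atoms: none
Why: Suzuki–Miyaura coupling, in which the C–Br bond activated by the ortho ester adds to zerovalent palladium much faster than the C–Cl bond of 2 under a triphenylphosphine catalyst, so the chloride is kept for step 6.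

Step 2
Reactants: 3 methyl 2-(4-chloro-2-fluorophenyl)-3,5-dimethoxybenzoate
Product: 4 methyl 2-(4-chloro-2-fluorophenyl)-3,5-dihydroxybenzoate
Conditions: BBr3, CH2Cl2, −78 °C to 0 °C; then H2O
Reagents that add atoms: none
Why: BBr3 cleavage of aryl methyl ethers, under which the hindered methyl ester and both aryl halides should survive at low temperature.

Step 3
Reactants: 4 methyl 2-(4-chloro-2-fluorophenyl)-3,5-dihydroxybenzoate
Product: 6 methyl 7-chloro-3-methoxydibenzofuran-1-carboxylate, via hydroxy ester 5 (not isolated)
Conditions: Cs2CO3, NMP, 150 °C; then MeI, 40 °C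
Reagents that add atoms: iodomethane, CI
Why: intramolecular nucleophilic aromatic substitution, in which only the phenoxide ortho to the biaryl bond can reach the C–F carbon and closes the furan ring (a known route from 2-(2-fluorophenyl)phenols to dibenzofurans), after which Williamson methylation caps the remaining phenoxide and re-forms any ester cleaved by the heating.

Step 4
Reactants: 7 isovanillin (3-hydroxy-4-methoxybenzaldehyde); 8 methyl 4-iodobenzoate
Product: 9 methyl 4-(5-formyl-2-methoxyphenoxy)benzoate
Conditions: CuI (10 mol%), N,N-dimethylglycine (20 mol%), Cs2CO3, dioxane, 90 °C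
Reagents that add atoms: none
Why: ligand-accelerated Ullmann diaryl ether synthesis between an electron-poor aryl iodide and a guaiacol-type phenoxide, mild enough to leave the aldehyde and the ester untouched.

Step 5
Reactants: 9 methyl 4-(5-formyl-2-methoxyphenoxy)benzoate
Product: 10 methyl 4-(2-methoxy-5-vinylphenoxy)benzoate
Conditions: Ph3PCH3Br, KOtBu, THF, 0 °C to rt
Reagents that add atoms: methyltriphenylphosphonium bromide, C[P+](c1ccccc1)(c1ccccc1)c1ccccc1.[Br-]
Why: Wittig methylenation, since the unstabilised ylide reacts with the aldehyde far faster than with the aryl ester.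

Step 6
Reactants: 10 methyl 4-(2-methoxy-5-vinylphenoxy)benzoate; 6 methyl 7-chloro-3-methoxydibenzofuran-1-carboxylate
Product: 12 methyl 3-methoxy-7-{2-[4-methoxy-3-(4-methoxycarbonylphenoxy)phenyl]ethyl}dibenzofuran-1-carboxylate, via alkylborane 11 (not isolated)
Conditions: 9-BBN, THF, 0 °C to rt; then 6, Pd(OAc)2 (3 mol%), SPhos (6 mol%), K3PO4, THF/H2O, 65 °C
Reagents that add atoms: none
Why: anti-Markovnikov hydroboration of the styrene gives the primary B-alkyl-9-BBN, which undergoes B-alkyl Suzuki–Miyaura coupling with the unhindered aryl chloride under a dialkylbiarylphosphine catalyst, so the ethano bridge at C-7 forms without a hydrogenation step.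

Step 7
Reactants: 12 methyl 3-methoxy-7-{2-[4-methoxy-3-(4-methoxycarbonylphenoxy)phenyl]ethyl}dibenzofuran-1-carboxylate
Product: 13 [4-(5-{2-[1-(hydroxymethyl)-3-methoxydibenzofuran-7-yl]ethyl}-2-methoxyphenoxy)phenyl]methanol
Conditions: LiAlH4, THF, 0 °C to rt
Reagents that add atoms: none
Why: hydride reduction of both aryl esters to benzylic alcohols, with the aryl ethers and the dibenzofuran inert to LiAlH4.

Step 8
Reactants: 13 [4-(5-{2-[1-(hydroxymethyl)-3-methoxydibenzofuran-7-yl]ethyl}-2-methoxyphenoxy)phenyl]methanol
Product: 14 1-(bromomethyl)-7-(2-{3-[4-(bromomethyl)phenoxy]-4-methoxyphenyl}ethyl)-3-methoxydibenzofuran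
Conditions: PBr3, CH2Cl2, 0 °C
Reagents that add atoms: phosphorus tribromide, BrP(Br)Br
Why: both primary benzylic alcohols are converted to bromides through their phosphite esters (SN2 by bromide), under cold conditions that spare the aryl methyl ethers.

Step 9
Reactants: 14 1-(bromomethyl)-7-(2-{3-[4-(bromomethyl)phenoxy]-4-methoxyphenyl}ethyl)-3-methoxydibenzofuran
Product: 15 asterelin A dimethyl ether (the 18-membered macrocycle with both phenols as methyl ethers)
Conditions: Na (excess), tetraphenylethylene (0.2 equiv), THF, −78 °C, slow addition of 14 (final ca. 2 mM)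
Reagents that add atoms: none
Why: Intramolecular Wurtz coupling: the soluble electron carrier disodium tetraphenylethylenediide, regenerated on the sodium surface, passes two electrons to one C–Br bond to give a benzylic sodium compound by way of the benzylic radical, and this carbanion displaces bromide from the second CH2Br group by SN2. The closest known reaction type is the Wurtz cyclisation of bis(bromomethyl)arenes used for cyclophanes and for macrocyclic bis(bibenzyl) diaryl ethers of this ring size. The 18-membered ring closes exo-tet at a primary benzylic carbon and gives the CH2–CH2 bond at its final oxidation level, so no alkene has to be reduced and no auxiliary removed. No stereocentre is formed. Ring closure must beat intermolecular coupling and reduction to ArCH3; slow addition at high dilution and −78 °C keep the carbanion concentration low, and because either bromide may be reduced first the two ends need no differentiation. The bent diaryl ether at the meta-substituted ring C and the flexible ethano bridge at C-7 let ring D fold back over ring B so that its benzylic carbon reaches the CH2 on C-1, and the carrier is too weak a reductant to cleave the dibenzofuran or aryl ether C–O bonds.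

Step 10
Reactants: 15 asterelin A dimethyl ether
Product: 16 asterelin A
Conditions: BBr3, CH2Cl2, −78 °C to rt; then H2O
Reagents that add atoms: none
Why: BBr3 demethylation of both aryl methyl ethers, while the diaryl ether and dibenzofuran C–O bonds offer no sp3 carbon for bromide attack and should survive.

**Compound list**

1 | methyl 2-bromo-3,5-dimethoxybenzoate | COC(=O)c1cc(OC)cc(OC)c1Br | starting material
2 | (4-chloro-2-fluorophenyl)boronic acid | OB(O)c1ccc(Cl)cc1F | starting material
3 | methyl 2-(4-chloro-2-fluorophenyl)-3,5-dimethoxybenzoate | COC(=O)c1cc(OC)cc(OC)c1-c1ccc(Cl)cc1F | intermediate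
4 | methyl 2-(4-chloro-2-fluorophenyl)-3,5-dihydroxybenzoate | COC(=O)c1cc(O)cc(O)c1-c1ccc(Cl)cc1F | intermediate
5 | methyl 7-chloro-3-hydroxydibenzofuran-1-carboxylate | COC(=O)c1cc(O)cc2oc3cc(Cl)ccc3c12 | intermediate
6 | methyl 7-chloro-3-methoxydibenzofuran-1-carboxylate | COC(=O)c1cc(OC)cc2oc3cc(Cl)ccc3c12 | intermediate
7 | isovanillin (3-hydroxy-4-methoxybenzaldehyde) | COc1ccc(C=O)cc1O | starting material
8 | methyl 4-iodobenzoate | COC(=O)c1ccc(I)cc1 | starting material
9 | methyl 4-(5-formyl-2-methoxyphenoxy)benzoate | COC(=O)c1ccc(Oc2cc(C=O)ccc2OC)cc1 | intermediate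
10 | methyl 4-(2-methoxy-5-vinylphenoxy)benzoate | COC(=O)c1ccc(Oc2cc(C=C)ccc2OC)cc1 | intermediate
11 | methyl 4-{5-[2-(9-borabicyclo[3.3.1]nonan-9-yl)ethyl]-2-methoxyphenoxy}benzoate | COC(=O)c1ccc(Oc2cc(CCB3C4CCCC3CCC4)ccc2OC)cc1 | intermediate
12 | methyl 3-methoxy-7-{2-[4-methoxy-3-(4-methoxycarbonylphenoxy)phenyl]ethyl}dibenzofuran-1-carboxylate | COC(=O)c1cc(OC)cc2oc3cc(CCc4ccc(OC)c(Oc5ccc(C(=O)OC)cc5)c4)ccc3c12 | intermediate
13 | [4-(5-{2-[1-(hydroxymethyl)-3-methoxydibenzofuran-7-yl]ethyl}-2-methoxyphenoxy)phenyl]methanol | OCc1cc(OC)cc2oc3cc(CCc4ccc(OC)c(Oc5ccc(CO)cc5)c4)ccc3c12 | intermediate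
14 | 1-(bromomethyl)-7-(2-{3-[4-(bromomethyl)phenoxy]-4-methoxyphenyl}ethyl)-3-methoxydibenzofuran | BrCc1cc(OC)cc2oc3cc(CCc4ccc(OC)c(Oc5ccc(CBr)cc5)c4)ccc3c12 | intermediate
15 | asterelin A dimethyl ether | COc1cc2c3c(c1)oc1cc(ccc13)CCc1ccc(OC)c(c1)Oc1ccc(cc1)CC2 | intermediate
16 | asterelin A | Oc1cc2c3c(c1)oc1cc(ccc13)CCc1ccc(O)c(c1)Oc1ccc(cc1)CC2 | target

**Step count and risks**

Total step count: 10. Longest linear sequence: 8 steps (steps 1, 2, 3, 6, 7, 8, 9, 10).

Steps most likely to fail:

Step 9. Intermolecular Wurtz coupling to oligomers and protonation of the benzylic carbanion to a methyl group may outrun the slow closure of the 18-membered ring. The fallback sets out from 13 and comes back at 15. The diol 13 is oxidised with MnO2 (CH2Cl2, rt) to the dialdehyde 7-{2-[3-(4-formylphenoxy)-4-methoxyphenyl]ethyl}-3-methoxydibenzofuran-1-carbaldehyde F1. An intramolecular McMurry coupling on low-valent titanium (TiCl4, Zn, pyridine, THF, reflux, slow addition), which binds both carbonyl groups to the metal before deoxygenation, should then close the ring to the Z-stilbene macrocycle (Z)-didehydroasterelin A dimethyl ether F2. Hydrogenation (H2, Pd/C, EtOAc) of the alkene gives 15.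

Step 3. Displacement of the unactivated fluoride may stall, so that prolonged heating of the diphenoxide leads to decomposition instead of furan closure. The fallback sets out from 1 and comes back at 5, which is then methylated to 6. Suzuki–Miyaura coupling of 1 with (4-chlorophenyl)boronic acid (Pd(PPh3)4, K2CO3, DME/H2O, 90 °C) gives methyl 2-(4-chlorophenyl)-3,5-dimethoxybenzoate F3, and BBr3 (CH2Cl2, −78 °C to 0 °C) gives methyl 2-(4-chlorophenyl)-3,5-dihydroxybenzoate F4. A phenol-directed C–H activation/C–O cyclisation (Pd(OAc)2, 3-nitropyridine, tert-butyl peroxybenzoate, C6F6/DMI, 90 °C) then closes the furan ring at either of the two equivalent ortho C–H bonds of ring B and gives 5. This cyclisation runs between divalent and tetravalent palladium and so should leave the C–Cl bond alone. Methylation (MeI, K2CO3, acetone) converts 5 to 6.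

Step 6. Protodeboronation of the primary alkylborane and β-hydride elimination of the alkylpalladium intermediate may outpace productive coupling and return the styrene. The fallback sets out from 6 and 10 and comes back at 12. A Heck reaction of 6 with 10 (Pd2(dba)3, P(t-Bu)3, Cy2NMe, dioxane, 110 °C), which involves no alkylmetal species, gives the E-stilbene methyl 3-methoxy-7-{(E)-2-[4-methoxy-3-(4-methoxycarbonylphenoxy)phenyl]ethenyl}dibenzofuran-1-carboxylate F5. Hydrogenation (H2, Pd/C, EtOAc) then saturates the alkene to give 12.

**Further compounds**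

F1 | step 9 | 7-{2-[3-(4-formylphenoxy)-4-methoxyphenyl]ethyl}-3-methoxydibenzofuran-1-carbaldehyde | O=Cc1cc(OC)cc2oc3cc(CCc4ccc(OC)c(Oc5ccc(C=O)cc5)c4)ccc3c12
F2 | step 9 | (Z)-didehydroasterelin A dimethyl ether | COc1cc2c3c(c1)oc1cc(ccc13)CCc1ccc(OC)c(c1)Oc1ccc(cc1)/C=C\2
F3 | step 3 | methyl 2-(4-chlorophenyl)-3,5-dimethoxybenzoate | COC(=O)c1cc(OC)cc(OC)c1-c1ccc(Cl)cc1
F4 | step 3 | methyl 2-(4-chlorophenyl)-3,5-dihydroxybenzoate | COC(=O)c1cc(O)cc(O)c1-c1ccc(Cl)cc1
F5 | step 6 | methyl 3-methoxy-7-{(E)-2-[4-methoxy-3-(4-methoxycarbonylphenoxy)phenyl]ethenyl}dibenzofuran-1-carboxylate | COC(=O)c1cc(OC)cc2oc3cc(/C=C/c4ccc(OC)c(Oc5ccc(C(=O)OC)cc5)c4)ccc3c12
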